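**Plan**
- **Cuts:** the quinone goes back to its bis-MOM hydroquinone. In each indole the pyrrole bonds N1–C2 and C3–C3a are cut. Then follow the two C(aryl)–C(sp) bonds at C3 and C6, the C5–CH2 (prenyl) bond and the C2–O bond of the central ring.
- **Enabling feature:** both indoles are joined through their C3 to C3 and C6 of the six-membered quinone ring and carry only hydrogen at C2 and N1. C3 and C2 of each pyrrole ring can therefore be the two carbons of a silyl-capped alkyne on the central ring, while N1 and the benzo ring (C3a–C7a) come from 2-iodoaniline.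
- **Forward:** the central ring is bought as symmetric 2,5-dibromohydroquinone. Oxygen at C2, prenyl at C5 and two silylalkynes at C3/C6 are added in that order. Both pyrrole rings then close in one flask, and desilylation, MOM cleavage and oxidation complete the quinone.
- **Stereochemistry:** the target has no stereocentre and no E/Z alkene. The control problem is regiochemical and is answered by the symmetry of the dibromide and by the silyl groups in the annulation.

Key step: step 6

Assumption: from compound 6 onward the central ring is numbered as in the quinone (C1 and C4 bear oxygen, C2 OMe, C3 and C6 the future indol-3-yl groups, C5 prenyl = 3-methylbut-2-en-1-yl). Slowly interconverting rotamers about aryl–indolyl axes are treated as one compound.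

Step 1
Reactants: 1 2,5-dibromohydroquinone
Product: 2 1,4-dibromo-2,5-bis(methoxymethoxy)benzene
Conditions: MOMCl, i-Pr2NEt, CH2Cl2, 0 °C → rt
Reagents that add atoms: chloromethyl methyl ether (MOMCl), COCCl
Why: Twofold O-alkylation of the phenols with the reactive chloromethyl ether (acetal protection) gives MOM ethers that withstand LDA, carbonate at 100 °C and fluoride and that, together with bromine, acidify the two remaining ring C–H bonds.

Step 2
Reactants: 2 1,4-dibromo-2,5-bis(methoxymethoxy)benzene
Product: 5 2,5-dibromo-3,6-bis(methoxymethoxy)phenol, via aryllithium 3 (not isolated), via dimethyl arylboronate 4 (not isolated)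
Conditions: LDA, THF, −78 °C; B(OMe)3, −78 °C → rt; 30% H2O2, aq NaOH, 0 °C
Reagents that add atoms: hydrogen peroxide, OO (the new oxygen); trimethyl borate, COB(OC)OC, supplies only the boron group of 4
Why: Directed ortho-lithiation with a non-nucleophilic amide base (no Br/Li exchange) removes one of two equivalent protons, each flanked by Br and OMOM, and borylation followed by peroxide oxidation (1,2-aryl shift from boron to oxygen) turns C–Li into the future C2–O bond, the symmetry of 2 removing any regiochemical question.

Step 3
Reactants: 5 2,5-dibromo-3,6-bis(methoxymethoxy)phenol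
Product: 6 3,6-dibromo-2-methoxy-1,4-bis(methoxymethoxy)benzene
Conditions: MeI, K2CO3, acetone, reflux
Reagents that add atoms: iodomethane (MeI), CI
Why: Williamson ether synthesis on the acidic, flanked phenol with the small electrophile MeI sets the C2 methoxy group and leaves bromides and acetals untouched.

Step 4
Reactants: 6 3,6-dibromo-2-methoxy-1,4-bis(methoxymethoxy)benzene; 7 prenyl bromide (1-bromo-3-methylbut-2-ene)
Product: 10 3,6-dibromo-2-methoxy-1,4-bis(methoxymethoxy)-5-prenylbenzene, via aryllithium 8 (not isolated), via arylcopper 9 (not isolated)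
Conditions: LDA, THF, −78 °C; CuBr·SMe2, −78 °C; 7, −78 → 0 °C
Reagents that add atoms: prenyl bromide (7), CC(C)=CCBr
Why: A second directed ortho-lithiation takes the only ring proton left (between OMOM and Br), transmetalation to copper at −78 °C forestalls loss of LiBr to an aryne, and the arylcopper displaces bromide at the primary carbon of 7 (SN2 allylation, the gem-dimethyl terminus being shielded from SN2′ attack); placing this step after all other strong-base chemistry keeps the doubly activated ArCH2–CH= protons away from base.

Step 5
Reactants: 10 3,6-dibromo-2-methoxy-1,4-bis(methoxymethoxy)-5-prenylbenzene; 11 (triethylsilyl)acetylene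
Product: 12 2-methoxy-1,4-bis(methoxymethoxy)-5-prenyl-3,6-bis[(triethylsilyl)ethynyl]benzene
Conditions: 11 (3 equiv), PdCl2(MeCN)2 (cat.), XPhos (cat.), Cs2CO3, MeCN, 85 °C
Reagents that add atoms: (triethylsilyl)acetylene (11), C#C[Si](CC)(CC)CC
Why: Twofold copper-free Sonogashira coupling, in which the bulky electron-rich biarylphosphine drives oxidative addition into the electron-rich, doubly ortho-substituted C–Br bonds and the rod-shaped acetylide fits between the flanking groups; SiEt3 is preferred to SiMe3 because it survives carbonate bases and weighs more heavily in the regiochemistry of step 6.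

Step 6
Reactants: 12 2-methoxy-1,4-bis(methoxymethoxy)-5-prenyl-3,6-bis[(triethylsilyl)ethynyl]benzene; 13 2-iodoaniline (two molecules incorporated)
Product: 15 3,3'-[2-methoxy-1,4-bis(methoxymethoxy)-5-prenylbenzene-3,6-diyl]bis[2-(triethylsilyl)-1H-indole], via mono-indole 14 (not isolated)
Conditions: 13 (3 equiv), Pd(OAc)2 (cat.), LiCl, Na2CO3, DMF, 100 °C
Reagents that add atoms: 2-iodoaniline (13), Nc1ccccc1I
Why: This is a Larock heteroannulation run twice in one flask: zerovalent palladium formed from Pd(OAc)2 inserts into the C–I bond of 13, and the divalent arylpalladium iodide adds syn across an alkyne of 12 so that the aniline carbon bonds to the alkyne carbon on the central ring (C3–C3a) while palladium takes the silyl-bearing carbon. The ortho-NH2 then displaces halide to give a six-membered palladacycle (Pd, N1, C7a, C3a, C3, C2), and carbonate-assisted C–N reductive elimination forms N1–C2, so each pyrrole ring arises by an intermolecular [3+2] annulation whose closing event contracts the palladacycle to the five-membered ring; the same cycle carries 14 (drawn for the less crowded C3 alkyne reacting first) on to 15. The closest known case is the annulation of 2-iodoaniline with 1-aryl-2-silylalkynes, which gives 3-aryl-2-silylindoles. The selectivity needed, twice, is regiochemical: SiEt3 must outrank the 2,6-disubstituted core aryl for the palladium-bearing carbon, which is favoured by its bulk, by the stabilisation of a C–Pd bond alpha to silicon and by the electron-rich core polarising the alkyne towards the silyl-bearing carbon. No stereocentre is formed, and any rotamers about the two new aryl–indolyl axes should merge once the silyl groups are removed in step 7. The trisubstituted prenyl alkene is a poor Heck acceptor, the MOM ethers are inert to carbonate in DMF, and the crowded aryl–C3 bonds already exist as slim alkyne bonds before any indole bulk is built.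

Step 7
Reactants: 15 3,3'-[2-methoxy-1,4-bis(methoxymethoxy)-5-prenylbenzene-3,6-diyl]bis[2-(triethylsilyl)-1H-indole]
Product: 16 3,3'-[2-methoxy-1,4-bis(methoxymethoxy)-5-prenylbenzene-3,6-diyl]bis(1H-indole)
Conditions: TBAF, THF, 60 °C
Reagents that add atoms: none
Why: Fluoride-induced protodesilylation of 2-silylindoles (fluoride attack on silicon, protonation of C2 by the water of the reagent) is a known non-acidic way to free C2–H and does not touch the MOM ethers, the methoxy group or the prenyl alkene.

Step 8
Reactants: 16 3,3'-[2-methoxy-1,4-bis(methoxymethoxy)-5-prenylbenzene-3,6-diyl]bis(1H-indole)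
Product: 18 3,6-di(1H-indol-3-yl)-2-methoxy-5-(3-methylbut-2-en-1-yl)cyclohexa-2,5-diene-1,4-dione (CNP0506434.0), via hydroquinone 17 (not isolated)
Conditions: HCl (ca. 1 M), MeOH–THF, rt, Ar; then Ag2O, CH2Cl2, rt
Reagents that add atoms: none
Why: Acid-catalysed transacetalisation with methanol cleaves both aryl MOM ethers, the excess methanol carrying off the methoxymethyl cation before it can attack indole C2 and the low acid strength and temperature holding back addition of the C4 hydroxyl to the prenyl alkene, and neutral Ag2O then dehydrogenates the very electron-rich hydroquinone 17 to the para-quinone without harming the indoles.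

**Compound list**
1 | 2,5-dibromohydroquinone | Oc1cc(Br)c(O)cc1Br | starting material
2 | 1,4-dibromo-2,5-bis(methoxymethoxy)benzene | COCOc1cc(Br)c(OCOC)cc1Br | intermediate
3 | 2,5-dibromo-3,6-bis(methoxymethoxy)phenyllithium | COCOc1c([Li])c(Br)c(OCOC)cc1Br | intermediate
4 | dimethyl [2,5-dibromo-3,6-bis(methoxymethoxy)phenyl]boronate | COCOc1c(B(OC)OC)c(Br)c(OCOC)cc1Br | intermediate
5 | 2,5-dibromo-3,6-bis(methoxymethoxy)phenol | COCOc1c(O)c(Br)c(OCOC)cc1Br | intermediate
6 | 3,6-dibromo-2-methoxy-1,4-bis(methoxymethoxy)benzene | COCOc1c(OC)c(Br)c(OCOC)cc1Br | intermediate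
7 | prenyl bromide (1-bromo-3-methylbut-2-ene) | CC(C)=CCBr | starting material
8 | C5-lithiated 6 | COCOc1c(OC)c(Br)c(OCOC)c([Li])c1Br | intermediate
9 | C5-arylcopper derived from 8 | COCOc1c(OC)c(Br)c(OCOC)c([Cu])c1Br | intermediate
10 | 3,6-dibromo-2-methoxy-1,4-bis(methoxymethoxy)-5-prenylbenzene | COCOc1c(OC)c(Br)c(OCOC)c(CC=C(C)C)c1Br | intermediate
11 | (triethylsilyl)acetylene | C#C[Si](CC)(CC)CC | starting material
12 | 2-methoxy-1,4-bis(methoxymethoxy)-5-prenyl-3,6-bis[(triethylsilyl)ethynyl]benzene | COCOc1c(OC)c(C#C[Si](CC)(CC)CC)c(OCOC)c(CC=C(C)C)c1C#C[Si](CC)(CC)CC | intermediate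
13 | 2-iodoaniline | Nc1ccccc1I | starting material
14 | mono-indole: 2-(triethylsilyl)indol-3-yl at C3 and (triethylsilyl)ethynyl still at C6 | COCOc1c(OC)c(-c2c([Si](CC)(CC)CC)[nH]c3ccccc23)c(OCOC)c(CC=C(C)C)c1C#C[Si](CC)(CC)CC | intermediate
15 | 3,3'-[2-methoxy-1,4-bis(methoxymethoxy)-5-prenylbenzene-3,6-diyl]bis[2-(triethylsilyl)-1H-indole] | COCOc1c(OC)c(-c2c([Si](CC)(CC)CC)[nH]c3ccccc23)c(OCOC)c(CC=C(C)C)c1-c1c([Si](CC)(CC)CC)[nH]c2ccccc12 | intermediate
16 | 3,3'-[2-methoxy-1,4-bis(methoxymethoxy)-5-prenylbenzene-3,6-diyl]bis(1H-indole) | COCOc1c(OC)c(-c2c[nH]c3ccccc23)c(OCOC)c(CC=C(C)C)c1-c1c[nH]c2ccccc12 | intermediate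
17 | 3,6-di(1H-indol-3-yl)-2-methoxy-5-prenylbenzene-1,4-diol | COc1c(O)c(-c2c[nH]c3ccccc23)c(CC=C(C)C)c(O)c1-c1c[nH]c2ccccc12 | intermediate
18 | 3,6-di(1H-indol-3-yl)-2-methoxy-5-(3-methylbut-2-en-1-yl)cyclohexa-2,5-diene-1,4-dione (CNP0506434.0) | COC1=C(c2c[nH]c3ccccc23)C(=O)C(CC=C(C)C)=C(c2c[nH]c3ccccc23)C1=O | target

Total step count: 8. Longest linear sequence: 8 (1 → 18).

**Steps most likely to fail**

**Step 6.**
- **Risk:** alkyne insertion at the two crowded triple bonds may be slow. The reaction may stall after the first annulation. Regiocontrol may erode if the doubly ortho-substituted core competes with silicon for the palladium-bearing carbon. The alkyne may also lose its silyl group before insertion.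
- **Fallback:** this sets out from 10 and joins preformed indoles instead of building them. A twofold Suzuki–Miyaura coupling is run with commercial 1-Boc-indol-3-ylboronic acid pinacol ester (Pd(OAc)2, SPhos, K3PO4, toluene–water, 95 °C). It should give the bis(1-Boc-indol-3-yl)arene F1. K2CO3 in methanol then removes both indole carbamates, and the route is rejoined at 16.

**Step 5.**
- **Risk:** oxidative addition into the hexasubstituted, electron-rich dibromide may be sluggish. That would lead to incomplete second coupling or reductive loss of bromine, most likely at C6 between OMOM and the prenyl CH2.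
- **Fallback:** this sets out from 6 and reverses the order of events. The same Sonogashira coupling with 11 is carried out before the prenyl group is present, giving the prenyl-free bis-alkyne F2. The lone C5–H (between OMOM and an alkynyl group) is then removed with the non-nucleophilic base LiTMP in THF at −78 °C to give the aryllithium F3. With no ortho bromine and hence no aryne pathway, F3 can be alkylated directly with 7, and the route is rejoined at 12.

**Step 8.**
- **Risk:** under proton acid the freed C4 hydroxyl may add to the protonated prenyl alkene (chroman ring closure). The methoxymethyl cation may be captured by indole C2.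
- **Fallback:** this sets out from 16 and avoids proton acid altogether. TMSOTf with 2,2'-bipyridyl in MeCN at 0 °C → rt exchanges aryl MOM ethers for silyl ethers, giving the bis(trimethylsilyl) ether F4. Neutral water cleaves F4, rejoining the route at hydroquinone 17, which is oxidised with Ag2O as before.

**Further compounds**
F1 | step 6 | di-tert-butyl 3,3'-[2-methoxy-1,4-bis(methoxymethoxy)-5-prenylbenzene-3,6-diyl]bis(1H-indole-1-carboxylate) | COCOc1c(OC)c(-c2cn(C(=O)OC(C)(C)C)c3ccccc23)c(OCOC)c(CC=C(C)C)c1-c1cn(C(=O)OC(C)(C)C)c2ccccc12
F2 | step 5 | 2-methoxy-1,4-bis(methoxymethoxy)-3,6-bis[(triethylsilyl)ethynyl]benzene | COCOc1c(OC)c(C#C[Si](CC)(CC)CC)c(OCOC)cc1C#C[Si](CC)(CC)CC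
F3 | step 5 | C5-lithiated F2 | COCOc1c(OC)c(C#C[Si](CC)(CC)CC)c(OCOC)c([Li])c1C#C[Si](CC)(CC)CC
F4 | step 8 | 3,3'-[2-methoxy-5-prenyl-1,4-bis(trimethylsilyloxy)benzene-3,6-diyl]bis(1H-indole) | COc1c(O[Si](C)(C)C)c(-c2c[nH]c3ccccc23)c(CC=C(C)C)c(O[Si](C)(C)C)c1-c1c[nH]c2ccccc12
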